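The cyclohexanone ring (C1 quaternary carbinol, C2 ketone, C3 methylene, C4 carbinol, C5 benzoyloxy carbon, C6 carbinol) holds a β-hydroxy ketone, C2(=O)–C3H2–C4H(OH). Disconnecting C3–C4 as an aldol, as dehydroquinate synthase and the Ferrier carbocyclization do, opens the carbocycle to a 6-deoxyhexos-5-ulose whose methyl ketone is masked as a terminal alkyne. In one operation divalent mercury hydrates the alkyne of an ethynyl-bearing furanose lactol to an α-mercurio ketone that adds to the lactol aldehyde, closing the six-membered ring and setting C4. C5, C6 and C1 come from D-mannose, C1 being made quaternary by hydroxymethylation with formaldehyde.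

Key step: step 6

Remark: lactols 2 and 7 are expected as anomeric mixtures; the anomeric carbon is opened in the following step, so it is left undefined in their SMILES. Intermediates carry sugar locants; C1–C6 of the target are as defined above.

Step 1
Reactants: 1 2,3:5,6-di-O-isopropylidene-α-D-mannofuranose
Product: 2 2-C-(hydroxymethyl)-2,3:5,6-di-O-isopropylidene-D-mannofuranose
Conditions: 37% aq. HCHO (excess), K2CO3, MeOH, 65 °C
Reagents that add atoms: formaldehyde, C=O
Why: Base-mediated crossed aldol addition of the C2 enolate of the ring-opened aldehyde to non-enolizable formaldehyde (aldol hydroxymethylation, known for 2,3-O-isopropylidene furanoses) should build the quaternary centre, and because only the one-carbon arm lying cis to C4 on the cis-fused dioxolane can reclose to the furanose lactol, the hydroxymethyl group ends up in the place of H2 with the manno configuration retained.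

Step 2
Reactants: 2 2-C-(hydroxymethyl)-2,3:5,6-di-O-isopropylidene-D-mannofuranose
Product: 3 1,2-dideoxy-3-C-(hydroxymethyl)-3,4:6,7-di-O-isopropylidene-D-manno-hept-1-ynitol
Conditions: dimethyl (1-diazo-2-oxopropyl)phosphonate, K2CO3, MeOH, rt to 40 °C
Reagents that add atoms: dimethyl (1-diazo-2-oxopropyl)phosphonate, COP(=O)(OC)C(=[N+]=[N-])C(C)=O
Why: Seyferth–Gilbert homologation in its Ohira–Bestmann form should convert the open-chain aldehyde tautomer of the lactol into the terminal alkyne with one added carbon, the quaternary α-carbon excluding epimerization and β-elimination, and it frees the 5-OH for acylation; no stereocentre is formed.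

Step 3
Reactants: 3 1,2-dideoxy-3-C-(hydroxymethyl)-3,4:6,7-di-O-isopropylidene-D-manno-hept-1-ynitol
Product: 4 5-O-benzoyl-3-C-(benzoyloxymethyl)-1,2-dideoxy-3,4:6,7-di-O-isopropylidene-D-manno-hept-1-ynitol
Conditions: BzCl, pyridine, DMAP (cat.), CH2Cl2, 0 °C to rt
Reagents that add atoms: benzoyl chloride, O=C(Cl)c1ccccc1
Why: DMAP-catalysed acylation (nucleophilic acyl substitution) should esterify the only two free hydroxyls, the primary one and the secondary 5-OH, which installs both benzoates of the target at once without touching a stereocentre.

Step 4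
Reactants: 4 5-O-benzoyl-3-C-(benzoyloxymethyl)-1,2-dideoxy-3,4:6,7-di-O-isopropylidene-D-manno-hept-1-ynitol
Product: 6 2-O-benzoyl-4-C-(benzoyloxymethyl)-5,6-dideoxy-3,4-O-isopropylidene-aldehydo-D-arabino-hex-5-ynose, via terminal diol 5 (not isolated)
Conditions: H5IO6 (1.5 equiv), EtOAc, 0 °C to rt
Reagents that add atoms: none
Why: Periodic acid should hydrolyse the less hindered terminal dioxolane in preference to the internal one on the quaternary carbon and cleave the liberated 6,7-diol in the same flask (Malaprade glycol cleavage), which unveils the aldehyde carbon without affecting any stereocentre.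

Step 5
Reactants: 6 2-O-benzoyl-4-C-(benzoyloxymethyl)-5,6-dideoxy-3,4-O-isopropylidene-aldehydo-D-arabino-hex-5-ynose
Product: 7 2-O-benzoyl-4-C-(benzoyloxymethyl)-5,6-dideoxy-D-arabino-hex-5-ynofuranose
Conditions: TFA–H2O (9:1), 0 °C to rt
Reagents that add atoms: none
Why: Acid-catalysed acetal hydrolysis should remove the remaining isopropylidene group, whereupon the freed tertiary 4-OH closes onto the aldehyde to a furanose lactol that masks the α-benzoyloxy aldehyde and holds the 2-O-benzoate trans to 3-OH on a five-membered ring, which disfavours acyl migration; the anomeric centre is the only new stereocentre and is lost in the next step.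

Step 6
Reactants: 7 2-O-benzoyl-4-C-(benzoyloxymethyl)-5,6-dideoxy-D-arabino-hex-5-ynofuranose
Product: 9 [(1S,2S,3R,4R)-3-(benzoyloxy)-1,2,4-trihydroxy-6-oxocyclohexyl]methyl benzoate, via α-mercurio ketone 8 (not isolated)
Conditions: Hg(OTf)2 (10 mol %), acetone–H2O (4:1), rt
Reagents that add atoms: water, O
Why: Proposed new method: divalent mercury should add water across the terminal alkyne in the Markovnikov sense (Kucherov oxymercuration) and the resulting enol tautomerizes to the α-mercurio methyl ketone 8, the very species through which a hex-5-enopyranoside passes in the Ferrier carbocyclization; the lactol opens to the aldehyde, the carbon-bound mercury enolate adds to it, and protonolysis of the mercury alkoxide returns the catalyst. The closest known reaction types are the catalytic Ferrier carbocyclization of 6-deoxyhex-5-enopyranosides and the Hg(OTf)2-catalysed hydration of terminal alkynes, and the bond formation parallels the enzymatic aldol of dehydroquinate synthase; what is new is the interception of the hydration intermediate by the tethered aldehyde. The six-membered carbocycle closes by a 6-(enolendo)-exo-trig aldol between the former terminal alkyne carbon (C3) and the aldehyde carbon (C4). The configuration of C4 is controlled by the existing stereocentres through a chair-like transition state in which mercury bridges the enolate and aldehyde oxygens while the benzoyloxy group at C5, the hydroxyl at C6 and the benzoyloxymethyl group at C1 sit equatorial, so that the new hydroxyl becomes axial, cis to the C5 benzoate and trans to the C6 hydroxyl, the sense found in Ferrier products. The step needs Markovnikov hydration and an aldol faster than protodemercuration: the terminal position of the alkyne secures the former, the near-neutral aqueous acetone and the six-membered closure favour the latter, and the fully substituted C1 leaves the former alkyne carbon as the only enolizable position of the ketone.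

Compound list
1 | 2,3:5,6-di-O-isopropylidene-α-D-mannofuranose | O[C@@H]1[C@H]2OC(C)(C)O[C@H]2[C@@H]([C@H]3COC(C)(C)O3)O1 | starting material
2 | 2-C-(hydroxymethyl)-2,3:5,6-di-O-isopropylidene-D-mannofuranose (anomeric mixture; hydroxymethyl in place of H2) | OC1[C@@]2(CO)OC(C)(C)O[C@H]2[C@@H]([C@H]3COC(C)(C)O3)O1 | intermediate
3 | 1,2-dideoxy-3-C-(hydroxymethyl)-3,4:6,7-di-O-isopropylidene-D-manno-hept-1-ynitol (free 5-OH and primary OH) | C#C[C@@]1(CO)OC(C)(C)O[C@H]1[C@H](O)[C@H]1COC(C)(C)O1 | intermediate
4 | 5-O-benzoyl-3-C-(benzoyloxymethyl)-1,2-dideoxy-3,4:6,7-di-O-isopropylidene-D-manno-hept-1-ynitol | C#C[C@@]1(COC(=O)c2ccccc2)OC(C)(C)O[C@H]1[C@H](OC(=O)c2ccccc2)[C@H]1COC(C)(C)O1 | intermediate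
5 | 5-O-benzoyl-3-C-(benzoyloxymethyl)-1,2-dideoxy-3,4-O-isopropylidene-D-manno-hept-1-ynitol (6,7-diol, formed in the flask in step 4) | C#C[C@@]1(COC(=O)c2ccccc2)OC(C)(C)O[C@H]1[C@H](OC(=O)c2ccccc2)[C@H](O)CO | intermediate
6 | 2-O-benzoyl-4-C-(benzoyloxymethyl)-5,6-dideoxy-3,4-O-isopropylidene-aldehydo-D-arabino-hex-5-ynose | C#C[C@@]1(COC(=O)c2ccccc2)OC(C)(C)O[C@H]1[C@H](OC(=O)c2ccccc2)C=O | intermediate
7 | 2-O-benzoyl-4-C-(benzoyloxymethyl)-5,6-dideoxy-D-arabino-hex-5-ynofuranose (anomeric mixture; ethynyl and benzoyloxymethyl both on C4) | C#C[C@@]1(COC(=O)c2ccccc2)OC(O)[C@@H](OC(=O)c2ccccc2)[C@@H]1O | intermediate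
8 | 2-O-benzoyl-4-C-(benzoyloxymethyl)-6-deoxy-6-(trifluoromethanesulfonyloxymercurio)-aldehydo-D-arabino-hexos-5-ulose (formed in the flask in step 6) | FC(F)(F)S(=O)(=O)O[Hg]CC(=O)[C@](O)(COC(=O)c1ccccc1)[C@@H](O)[C@H](OC(=O)c1ccccc1)C=O | intermediate
9 | [(1S,2S,3R,4R)-3-(benzoyloxy)-1,2,4-trihydroxy-6-oxocyclohexyl]methyl benzoate (CNP0127041.1) | O=C(OC[C@@]1(O)C(=O)C[C@@H](O)[C@@H](OC(=O)c2ccccc2)[C@@H]1O)c1ccccc1 | target

Total step count: 6. Longest linear sequence: 6 steps (1 to 9).

Steps most likely to fail

Step 6 (bears the label). Protodemercuration of the α-mercurio ketone may outrun the aldol if the lactol opens too slowly, so that the alkyne is only hydrated, and the acidic medium could also dehydrate the β-hydroxy ketone. The fallback uses known chemistry, sets out from 7 and comes back at 9. Gold-catalysed Markovnikov hydration of the alkyne (Ph3PAuNTf2, aqueous 1,4-dioxane, 60 °C) should give the methyl ketone 2-O-benzoyl-4-C-(benzoyloxymethyl)-6-deoxy-D-arabino-hexos-5-ulo-1,4-furanose F1. The base-promoted intramolecular aldol known for aldohexos-5-uloses (DBU, 0.2 equiv, CH2Cl2, −20 °C) should then close the C3–C4 bond to 9. Without the mercury bridge the configuration at C4 rests only on the chair preference, so it would have to be checked.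

Step 2. The homologation may be slow because little of the hindered lactol is open and the aldehyde is of neopentyl type, and carbonate in methanol may in the meantime cause retro-aldol loss of formaldehyde. The fallback sets out from 2 and comes back at 3. Wittig chloromethylenation (Ph3P=CHCl from (chloromethyl)triphenylphosphonium chloride and n-BuLi, THF, −78 °C to rt, excess ylide to cover the two hydroxyls) should give (E/Z)-1-chloro-1,2-dideoxy-3-C-(hydroxymethyl)-3,4:6,7-di-O-isopropylidene-D-manno-hept-1-enitol F2. Dehydrochlorination with excess n-BuLi (THF, −78 to 0 °C) should then give alkyne 3.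

Step 5. Hydrolysis of the hindered, electron-poor dioxolane may be slow, which leaves time for acid-promoted migration of the secondary benzoate to the freed neighbouring hydroxyl before the lactol closes. The fallback reverses the order, sets out from 6 and comes back at 9. The conditions of step 6 (or the stepwise hydration and aldol of the first fallback) are applied to 6, in which the aldehyde is free, to give the 1,2-O-isopropylidene acetal of 9 F3. The acetal is then removed last (TFA–H2O, 0 °C, short contact).

Further compounds
F1 | step 6 | 2-O-benzoyl-4-C-(benzoyloxymethyl)-6-deoxy-D-arabino-hexos-5-ulo-1,4-furanose (anomeric mixture) | CC(=O)[C@@]1(COC(=O)c2ccccc2)OC(O)[C@@H](OC(=O)c2ccccc2)[C@@H]1O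
F2 | step 2 | (E/Z)-1-chloro-1,2-dideoxy-3-C-(hydroxymethyl)-3,4:6,7-di-O-isopropylidene-D-manno-hept-1-enitol | ClC=C[C@@]1(CO)OC(C)(C)O[C@H]1[C@H](O)[C@H]1COC(C)(C)O1
F3 | step 5 | 1,2-O-isopropylidene acetal of 9 (dioxolane across the tertiary 1-OH and the 2-OH, locants of the name of 9) | O=C1C[C@@H](O)[C@@H](OC(=O)c2ccccc2)[C@@H]2OC(C)(C)O[C@]12COC(=O)c1ccccc1
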